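**Retrosynthetic overview**
1. Numbering: alcohol chain C1 (terminal =CH2) to C15 (C9 = ketone carbon, C14 = ester carbinol), acid C1' to C11'. First cut: ester O14–C1' (Yamaguchi), giving the C1–C15 chain and epoxy dienoic acid 29 (oxirane by Sharpless epoxidation, C6'=C7' by Julia–Kocienski olefination).
2. Key cut: C8–C9 and C9–C10 are made in one flask around a one-carbon linchpin. C9 is C2 of 2-silyl-1,3-dithiane 30: it opens terminal oxirane 8 (C1–C8), hands its silyl group to O7 (1,4-Brook shift), then acylates on δ-lactone 17 (C10–C15).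
3. Enabling feature: the C7(OH)–C8H2–C9(=O)–C10(OH) array. C9 is a carbonyl carbon flanked by a CH2 that is β to a secondary carbinol (C7–O/C8 = oxirane retron) and by an oxygenated carbon (C10 = acyl retron), so C9 can act twice as a nucleophile. The six atoms C10–C11–C12–C13–C14–O14 can be tied into a δ-lactone ring that delivers C10 as an acyl group and sets O14 free for the ester.
4. Stereocentres: C5 from (R)-2-methylglycidol, C7 by hydrolytic kinetic resolution, C11/C12 by Sharpless epoxidation and AlMe3 opening, C14 from (R)-propylene oxide, C10 by Felkin–Anh reduction of the C10 ketone.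
5. Rings: oxirane of 8 (step 3) and δ-lactone 16 (step 12) are temporary and are both opened in the key step. The dithiane ring comes with 30 and is removed in step 26. The oxirane of 21 (step 16) is the only ring of the target and is kept to the end.

Key step: step 23

Remark: compounds 1, 10 and 30 are taken as purchased (1 and 10 enantiopure). Names in the compound list are systematic and number independently of the C1–C15 locants used in the text.
Remark: hydroxy ketone 34 may equilibrate with its six-membered lactol; both react through the open form in step 24, and the open form is the one drawn.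

**Oxirane 8 (C1–C8)**

Step 1
Reactants: 1 (R)-2-methylglycidol
Product: 2 (2S)-2-methylpent-4-ene-1,2-diol
Conditions: CH2=CHMgBr (2.5 equiv), CuI (10 mol%), THF, −30 → 0 °C; aq NH4Cl
Reagents that add atoms: vinylmagnesium bromide, C=C[Mg]Br
Why: Copper-catalysed Grignard opening (SN2) at the unsubstituted oxirane carbon; the quaternary carbinol carbon (C5 of the target) is not a reacting centre and keeps the configuration bought with 1.

Step 2
Reactants: 2 (2S)-2-methylpent-4-ene-1,2-diol
Product: 3 (2S)-2-methyl-1,2-bis(triethylsilyloxy)pent-4-ene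
Conditions: Et3SiOTf (2.5 equiv), 2,6-lutidine, CH2Cl2, −78 → 0 °C
Reagents that add atoms: triethylsilyl trifluoromethanesulfonate, CC[Si](CC)(CC)OS(=O)(=O)C(F)(F)F
Why: Silylation with the silyl triflate, reactive enough to cap the tertiary as well as the primary hydroxyl, removes all acidic protons before the later organometallic steps.

Step 3
Reactants: 3 (2S)-2-methyl-1,2-bis(triethylsilyloxy)pent-4-ene
Product: 4 2-[(2S)-2-methyl-2,3-bis(triethylsilyloxy)propyl]oxirane (both epimers at the oxirane carbon)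
Conditions: mCPBA, NaHCO3, CH2Cl2, 0 °C → rt
Reagents that add atoms: mCPBA, OOC(=O)c1cccc(Cl)c1
Why: Prilezhaev epoxidation of the only alkene; the remote quaternary centre should give no useful facial bias, so both C7 epimers are expected and are sorted in step 4.

Step 4
Reactants: 4 2-[(2S)-2-methyl-2,3-bis(triethylsilyloxy)propyl]oxirane (both epimers)
Product: 5 (2R)-2-[(2S)-2-methyl-2,3-bis(triethylsilyloxy)propyl]oxirane
Conditions: (R,R)-(salen)Co(OAc) (1 mol%), H2O (0.55 equiv), THF, 0 °C → rt
Reagents that add atoms: none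
Why: Jacobsen hydrolytic kinetic resolution, in which the catalyst and not the substrate decides: the (S)-oxirane epimer is hydrolysed to the diol and the (R)-oxirane 5 (C7 of the target) should be recovered, at most half of the material, the catalyst antipode that spares (R)-alkyloxiranes being the one required (to be confirmed in the first run).

Step 5
Reactants: 5 (2R)-2-[(2S)-2-methyl-2,3-bis(triethylsilyloxy)propyl]oxirane
Product: 6 (2S)-2-methyl-3-[(2R)-oxiran-2-yl]-2-(triethylsilyloxy)propanal
Conditions: (COCl)2, DMSO, CH2Cl2, −78 → −30 °C; Et3N, −78 °C → rt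
Reagents that add atoms: none
Why: Swern conditions are known to cleave and oxidise a primary triethylsilyl ether in one operation while a tertiary one and an oxirane survive, so the aldehyde is reached without a separate deprotection.

Step 6
Reactants: 6 (2S)-2-methyl-3-[(2R)-oxiran-2-yl]-2-(triethylsilyloxy)propanal
Product: 7 (2E,4S)-2,4-dimethyl-5-[(2R)-oxiran-2-yl]-4-(triethylsilyloxy)pent-2-enal
Conditions: Ph3P=C(CH3)CHO (1.5 equiv), toluene, 90 °C
Reagents that add atoms: 2-(triphenylphosphoranylidene)propanal, CC(C=O)=P(c1ccccc1)(c1ccccc1)c1ccccc1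
Why: Wittig olefination with the stabilised formyl ylide, reversible in its first step and therefore E-selective (the new CHO ends trans to the quaternary carbon), sets the C3=C4 geometry.

Step 7
Reactants: 7 (2E,4S)-2,4-dimethyl-5-[(2R)-oxiran-2-yl]-4-(triethylsilyloxy)pent-2-enal
Product: 8 (2R)-2-[(2S,3E)-2,4-dimethyl-2-(triethylsilyloxy)hexa-3,5-dien-1-yl]oxirane
Conditions: Ph3PCH3Br, KHMDS, THF, 0 °C; then 7, −78 → 0 °C
Reagents that add atoms: methyltriphenylphosphonium bromide, C[P+](c1ccccc1)(c1ccccc1)c1ccccc1.[Br-]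
Why: Wittig methylenation by 1,2-addition of the non-stabilised ylide to the enal completes the diene; the oxirane and silyl ether are inert to the ylide at low temperature.

**Lactone 17 (C10–C15)**

Step 8
Reactants: 9 prop-2-yn-1-ol; 10 (R)-propylene oxide
Product: 11 (5R)-hex-2-yne-1,5-diol
Conditions: n-BuLi (2.1 equiv), THF, −78 → 0 °C; 10, DMPU, 0 °C → rt; aq NH4Cl
Reagents that add atoms: none
Why: Alkynylation: the C,O-dilithio derivative of 9 opens the oxirane at its CH2 carbon (SN2), so the carbinol centre (C14 of the target) keeps the configuration of 10.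

Step 9
Reactants: 11 (5R)-hex-2-yne-1,5-diol
Product: 12 (2E,5R)-hex-2-ene-1,5-diol
Conditions: NaAlH2(OCH2CH2OMe)2, THF, 0 °C → rt; aq Rochelle salt
Reagents that add atoms: none
Why: Alkoxide-directed trans-hydroalumination of the propargylic alcohol followed by protonolysis gives the E-alkene only.

Step 10
Reactants: 12 (2E,5R)-hex-2-ene-1,5-diol
Product: 13 (2R)-1-[(2R,3R)-3-(hydroxymethyl)oxiran-2-yl]propan-2-ol
Conditions: Ti(OiPr)4 (0.2 equiv), D-(−)-diethyl tartrate (0.24 equiv), t-BuOOH, 4 Å MS, CH2Cl2, −20 °C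
Reagents that add atoms: tert-butyl hydroperoxide, CC(C)(C)OO
Why: Sharpless asymmetric epoxidation of the primary allylic alcohol; the D-tartrate ligand delivers oxygen to the face that gives the (2R,3R)-oxirane (reagent control, as for other E-allylic alcohols), which fixes C11 and prepares C12.

Step 11
Reactants: 13 (2R)-1-[(2R,3R)-3-(hydroxymethyl)oxiran-2-yl]propan-2-ol
Product: 14 (2S,3S,5R)-3-methylhexane-1,2,5-triol
Conditions: AlMe3 (4 equiv), CH2Cl2/hexane, −30 °C → rt; aq Rochelle salt
Reagents that add atoms: trimethylaluminium, C[Al](C)C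
Why: Trimethylaluminium opening of a 2,3-epoxy alcohol: the aluminium alkoxide directs methyl to C3 with inversion (SN2), giving the 2-hydroxy-3-methyl array with C11 retained and C12 set.

Step 12
Reactants: 14 (2S,3S,5R)-3-methylhexane-1,2,5-triol
Product: 16 (3S,4S,6R)-3-hydroxy-4,6-dimethyloxan-2-one, via lactol 15 (not isolated)
Conditions: TEMPO (0.2 equiv), PhI(OAc)2 (2.5 equiv), CH2Cl2, rt
Reagents that add atoms: none
Why: Oxoammonium (TEMPO) oxidation is selective for the primary alcohol; the hydroxy aldehyde closes with O14 to the six-membered lactol 15, which is oxidised again to the δ-lactone (oxidative lactonisation, 6-exo-trig addition to the aldehyde), while the secondary carbinols and all stereocentres stay untouched.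

Step 13
Reactants: 16 (3S,4S,6R)-3-hydroxy-4,6-dimethyloxan-2-one
Product: 17 (3S,4S,6R)-3-(tert-butyldimethylsilyloxy)-4,6-dimethyloxan-2-one
Conditions: TBSCl, imidazole, DMF, rt
Reagents that add atoms: tert-butyldimethylsilyl chloride, CC(C)(C)[Si](C)(C)Cl
Why: Standard silylation of the remaining secondary hydroxyl; the bulky, non-chelating TBS ether at C11 is chosen because it later steers the C10 reduction.

**Acid 29 (C1'–C11')**

Step 14
Reactants: 18 3-methylbutanal
Product: 19 ethyl (2E)-5-methylhex-2-enoate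
Conditions: (EtO)2P(O)CH2CO2Et, NaH, THF, 0 °C → rt
Reagents that add atoms: triethyl phosphonoacetate, CCOC(=O)CP(=O)(OCC)OCC
Why: Horner–Wadsworth–Emmons olefination with a stabilised phosphonate anion, E-selective under thermodynamic control.

Step 15
Reactants: 19 ethyl (2E)-5-methylhex-2-enoate
Product: 20 (2E)-5-methylhex-2-en-1-ol
Conditions: i-Bu2AlH (2.2 equiv), CH2Cl2, −78 °C; aq Rochelle salt
Reagents that add atoms: none
Why: 1,2-Reduction of the enoate by the aluminium hydride gives the allylic alcohol without touching the alkene.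

Step 16
Reactants: 20 (2E)-5-methylhex-2-en-1-ol
Product: 21 [(2R,3R)-3-(2-methylpropyl)oxiran-2-yl]methanol
Conditions: Ti(OiPr)4 (0.1 equiv), D-(−)-diethyl tartrate (0.12 equiv), t-BuOOH, 4 Å MS, CH2Cl2, −20 °C
Reagents that add atoms: tert-butyl hydroperoxide, CC(C)(C)OO
Why: Sharpless asymmetric epoxidation; the D-tartrate ligand should give the (2R,3R)-oxirane, which carries the two oxirane centres of the target.

Step 17
Reactants: 21 [(2R,3R)-3-(2-methylpropyl)oxiran-2-yl]methanol
Product: 22 (2S,3R)-3-(2-methylpropyl)oxirane-2-carbaldehyde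
Conditions: Dess–Martin periodinane, NaHCO3, CH2Cl2, 0 °C → rt
Reagents that add atoms: none
Why: Buffered Dess–Martin oxidation of the primary alcohol under non-acidic and non-basic conditions keeps the configurationally sensitive epoxy aldehyde intact.

Step 18
Reactants: 23 5-bromopent-1-ene; 24 methyl methacrylate
Product: 25 methyl (2E)-6-bromo-2-methylhex-2-enoate
Conditions: second-generation Grubbs catalyst (3 mol%), 24 (5 equiv), CH2Cl2, 40 °C
Reagents that add atoms: none
Why: Olefin cross metathesis between a reactive terminal alkene and slowly homodimerising methacrylate (used in excess) gives the trisubstituted enoate, E by thermodynamic control, with loss of ethene.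

Step 19
Reactants: 25 methyl (2E)-6-bromo-2-methylhex-2-enoate
Product: 26 methyl (2E)-2-methyl-6-[(1-phenyl-1H-tetrazol-5-yl)sulfanyl]hex-2-enoate
Conditions: 1-phenyl-1H-tetrazole-5-thiol, K2CO3, DMF, rt
Reagents that add atoms: 1-phenyl-1H-tetrazole-5-thiol, Sc1nnnn1-c1ccccc1
Why: SN2 displacement of the primary bromide by the soft thiolate (S-alkylation).

Step 20
Reactants: 26 methyl (2E)-2-methyl-6-[(1-phenyl-1H-tetrazol-5-yl)sulfanyl]hex-2-enoate
Product: 27 methyl (2E)-2-methyl-6-[(1-phenyl-1H-tetrazol-5-yl)sulfonyl]hex-2-enoate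
Conditions: (NH4)6Mo7O24·4H2O (0.1 equiv), 30% H2O2, EtOH, 0 °C → rt
Reagents that add atoms: hydrogen peroxide, OO
Why: Molybdate-catalysed peroxide oxidation of sulfide to sulfone; the electron-poor enoate is not epoxidised.

Step 21
Reactants: 27 methyl (2E)-2-methyl-6-[(1-phenyl-1H-tetrazol-5-yl)sulfonyl]hex-2-enoate; 22 (2S,3R)-3-(2-methylpropyl)oxirane-2-carbaldehyde
Product: 28 methyl (2E,6E)-2-methyl-7-[(2R,3R)-3-(2-methylpropyl)oxiran-2-yl]hepta-2,6-dienoate
Conditions: KHMDS, DME, −60 °C; then 22, −60 °C → rt; aq NH4Cl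
Reagents that add atoms: none
Why: Julia–Kocienski olefination: the metallated phenyltetrazolyl sulfone adds to the aldehyde, Smiles rearrangement and loss of SO2 and tetrazolone follow, and the potassium/DME conditions favour the anti adduct and hence the E-alkene (C6'=C7'); the oxirane centres are not involved.

Step 22
Reactants: 28 methyl (2E,6E)-2-methyl-7-[(2R,3R)-3-(2-methylpropyl)oxiran-2-yl]hepta-2,6-dienoate
Product: 29 (2E,6E)-2-methyl-7-[(2R,3R)-3-(2-methylpropyl)oxiran-2-yl]hepta-2,6-dienoic acid
Conditions: LiOH, THF/MeOH/H2O, rt; NaH2PO4 buffer (pH 4.5)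
Reagents that add atoms: lithium hydroxide, [Li+].[OH-]
Why: Saponification of the methyl ester; the vinyl oxirane tolerates aqueous base and the acidification is kept at pH 4.5 to avoid its opening.

**Fragment union and end game**

Step 23
Reactants: 30 2-(tert-butyldimethylsilyl)-1,3-dithiane; 8 (2R)-2-[(2S,3E)-2,4-dimethyl-2-(triethylsilyloxy)hexa-3,5-dien-1-yl]oxirane; 17 (3S,4S,6R)-3-(tert-butyldimethylsilyloxy)-4,6-dimethyloxan-2-one
Product: 34 (2S,3S,5R)-2-(tert-butyldimethylsilyloxy)-1-{2-[(2R,4S,5E)-2-(tert-butyldimethylsilyloxy)-4,6-dimethyl-4-(triethylsilyloxy)octa-5,7-dien-1-yl]-1,3-dithian-2-yl}-5-hydroxy-3-methylhexan-1-one, via lithiated silyl dithiane 31 (not isolated), via lithium alkoxide 32 (not isolated), via Brook-shifted lithiodithiane 33 (not isolated)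
Conditions: 30, t-BuLi, Et2O, −78 → −45 °C; 8, Et2O, −78 → −25 °C; HMPA, THF, −78 → −45 °C; 17, THF, −78 °C; aq NH4Cl (−78 °C)
Reagents that add atoms: none
Why: Lithiated 30 (31) opens the oxirane of 8 at its unsubstituted carbon C8 in an SN2 step that forms C8–C9 and leaves the C7–O bond, and hence the C7 configuration, untouched; in ether the resulting alkoxide 32 is stable, and only on addition of HMPA does silicon migrate from carbon to oxygen (1,4-Brook rearrangement), which caps O7 as its TBS ether and regenerates a dithiane carbanion at C9 (33). This anion then adds to the carbonyl of lactone 17 (Corey–Seebach acylation) and the tetrahedral intermediate opens, so that C9–C10 is formed, C10 arrives as a ketone and O14 is released as the only free hydroxyl. The closest known reaction type is the solvent-controlled one-flask linchpin coupling of 2-silyl-1,3-dithianes with two electrophiles (anion relay chemistry), combined with the standard acylation of 2-lithio-1,3-dithianes by lactones. No ring is closed (the oxirane and the lactone ring are opened) and no stereocentre is created: C5, C7, C11, C12 and C14 are carried in from 8 and 17. The step needs order and chemoselectivity: the Brook shift must wait until 8 is consumed (secured by ether as solvent and late addition of HMPA), each electrophile must react once (equimolar 31, and the bulky 2,2-disubstituted acyl dithiane cannot be attacked again), and acylation must beat enolisation of 17 (low temperature, the hindered oxygen-substituted C11–H is a poor acid), while the diene, the silyl ethers and the absence of acidic protons in 8 keep both fragments compatible with the anionic cascade.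

Step 24
Reactants: 34 (2S,3S,5R)-2-(tert-butyldimethylsilyloxy)-1-{2-[(2R,4S,5E)-2-(tert-butyldimethylsilyloxy)-4,6-dimethyl-4-(triethylsilyloxy)octa-5,7-dien-1-yl]-1,3-dithian-2-yl}-5-hydroxy-3-methylhexan-1-one
Product: 35 (1R,2S,3S,5R)-2-(tert-butyldimethylsilyloxy)-1-{2-[(2R,4S,5E)-2-(tert-butyldimethylsilyloxy)-4,6-dimethyl-4-(triethylsilyloxy)octa-5,7-dien-1-yl]-1,3-dithian-2-yl}-3-methylhexane-1,5-diol
Conditions: NaBH4, MeOH/THF, −40 → 0 °C
Reagents that add atoms: none
Why: Felkin–Anh (polar) control: hydride should attack the C10 carbonyl anti to the C11–OSi bond and past the C11–H, which gives the 10,11-syn (10R) diol monoether, the bulky, poorly coordinating TBS ether and the sodium counter-ion in methanol disfavouring the chelate that would lead to the C10 epimer.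

Step 25
Reactants: 35 (1R,2S,3S,5R)-2-(tert-butyldimethylsilyloxy)-1-{2-[(2R,4S,5E)-2-(tert-butyldimethylsilyloxy)-4,6-dimethyl-4-(triethylsilyloxy)octa-5,7-dien-1-yl]-1,3-dithian-2-yl}-3-methylhexane-1,5-diol; 29 (2E,6E)-2-methyl-7-[(2R,3R)-3-(2-methylpropyl)oxiran-2-yl]hepta-2,6-dienoic acid
Product: 37 (2R,4S,5S,6R)-5-(tert-butyldimethylsilyloxy)-6-{2-[(2R,4S,5E)-2-(tert-butyldimethylsilyloxy)-4,6-dimethyl-4-(triethylsilyloxy)octa-5,7-dien-1-yl]-1,3-dithian-2-yl}-6-hydroxy-4-methylhexan-2-yl (2E,6E)-2-methyl-7-[(2R,3R)-3-(2-methylpropyl)oxiran-2-yl]hepta-2,6-dienoate, via mixed anhydride 36 (not isolated)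
Conditions: 29, 2,4,6-trichlorobenzoyl chloride, Et3N, THF, rt; then 35, DMAP, toluene, rt
Reagents that add atoms: none
Why: Yamaguchi esterification: the mixed anhydride 36 acylates, through the acylpyridinium, the unhindered C14 hydroxyl, while the C10 hydroxyl, flanked by the dithiane quaternary carbon and the C11 silyl ether, should stay free; the dithiane still masks the ketone so that C10 cannot epimerise under the basic conditions.

Step 26
Reactants: 37 (the C14 ester with the dithiane at C9)
Product: 38 (2R,4S,5S,6R,9R,11S,12E)-5,9-bis(tert-butyldimethylsilyloxy)-6-hydroxy-4,11,13-trimethyl-7-oxo-11-(triethylsilyloxy)pentadeca-12,14-dien-2-yl (2E,6E)-2-methyl-7-[(2R,3R)-3-(2-methylpropyl)oxiran-2-yl]hepta-2,6-dienoate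
Conditions: MeI, CaCO3, MeCN/H2O 9:1, 40 °C, dark
Reagents that add atoms: water, O
Why: Alkylative hydrolysis of the dithiane (S-methylation, ring opening, attack of water) under neutral, non-oxidising conditions that the diene, the vinyl oxirane and the silyl ethers should survive; it removes the linchpin ring and unveils the C9 ketone.

Step 27
Reactants: 38 (the tris-silyl ether of the target)
Product: 39 (2R,4S,5S,6R,9R,11S,12E)-5,6,9,11-tetrahydroxy-4,11,13-trimethyl-7-oxopentadeca-12,14-dien-2-yl (2E,6E)-2-methyl-7-[(2R,3R)-3-(2-methylpropyl)oxiran-2-yl]hepta-2,6-dienoate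
Conditions: (Me2N)3S(Me3SiF2) (TASF), DMF/H2O, 0 °C → rt
Reagents that add atoms: none
Why: Fluoride-induced cleavage of the three silyl ethers with a nearly neutral fluoride source, chosen because the β-hydroxy/α-hydroxy ketone (retro-aldol, elimination, C10 epimerisation) and the vinyl oxirane tolerate neither acid nor strongly basic fluoride.

**Compound list**
1 | (R)-2-methylglycidol, [(2R)-2-methyloxiran-2-yl]methanol | OC[C@@]1(C)OC1 | starting material
2 | (2S)-2-methylpent-4-ene-1,2-diol | OC[C@@](C)(O)CC=C | intermediate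
3 | (2S)-2-methyl-1,2-bis(triethylsilyloxy)pent-4-ene | CC[Si](CC)(CC)OC[C@@](C)(O[Si](CC)(CC)CC)CC=C | intermediate
4 | 2-[(2S)-2-methyl-2,3-bis(triethylsilyloxy)propyl]oxirane (both epimers at the oxirane carbon) | CC[Si](CC)(CC)OC[C@@](C)(O[Si](CC)(CC)CC)CC1CO1 | intermediate
5 | (2R)-2-[(2S)-2-methyl-2,3-bis(triethylsilyloxy)propyl]oxirane | CC[Si](CC)(CC)OC[C@@](C)(O[Si](CC)(CC)CC)C[C@@H]1CO1 | intermediate
6 | (2S)-2-methyl-3-[(2R)-oxiran-2-yl]-2-(triethylsilyloxy)propanal | O=C[C@@](C)(O[Si](CC)(CC)CC)C[C@@H]1CO1 | intermediate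
7 | (2E,4S)-2,4-dimethyl-5-[(2R)-oxiran-2-yl]-4-(triethylsilyloxy)pent-2-enal | O=C/C(C)=C/[C@@](C)(O[Si](CC)(CC)CC)C[C@@H]1CO1 | intermediate
8 | (2R)-2-[(2S,3E)-2,4-dimethyl-2-(triethylsilyloxy)hexa-3,5-dien-1-yl]oxirane | C=C/C(C)=C/[C@@](C)(O[Si](CC)(CC)CC)C[C@@H]1CO1 | intermediate
9 | prop-2-yn-1-ol | C#CCO | starting material
10 | (R)-propylene oxide, (2R)-2-methyloxirane | C[C@@H]1CO1 | starting material
11 | (5R)-hex-2-yne-1,5-diol | OCC#CC[C@@H](C)O | intermediate
12 | (2E,5R)-hex-2-ene-1,5-diol | OC/C=C/C[C@@H](C)O | intermediate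
13 | (2R)-1-[(2R,3R)-3-(hydroxymethyl)oxiran-2-yl]propan-2-ol | OC[C@H]1O[C@@H]1C[C@@H](C)O | intermediate
14 | (2S,3S,5R)-3-methylhexane-1,2,5-triol | OC[C@@H](O)[C@@H](C)C[C@@H](C)O | intermediate
15 | (3S,4S,6R)-4,6-dimethyloxane-2,3-diol (lactol, not isolated) | OC1[C@@H](O)[C@@H](C)C[C@@H](C)O1 | intermediate
16 | (3S,4S,6R)-3-hydroxy-4,6-dimethyloxan-2-one | O=C1[C@@H](O)[C@@H](C)C[C@@H](C)O1 | intermediate
17 | (3S,4S,6R)-3-(tert-butyldimethylsilyloxy)-4,6-dimethyloxan-2-one | O=C1[C@@H](O[Si](C)(C)C(C)(C)C)[C@@H](C)C[C@@H](C)O1 | intermediate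
18 | 3-methylbutanal | CC(C)CC=O | starting material
19 | ethyl (2E)-5-methylhex-2-enoate | CCOC(=O)/C=C/CC(C)C | intermediate
20 | (2E)-5-methylhex-2-en-1-ol | OC/C=C/CC(C)C | intermediate
21 | [(2R,3R)-3-(2-methylpropyl)oxiran-2-yl]methanol | OC[C@H]1O[C@@H]1CC(C)C | intermediate
22 | (2S,3R)-3-(2-methylpropyl)oxirane-2-carbaldehyde | O=C[C@H]1O[C@@H]1CC(C)C | intermediate
23 | 5-bromopent-1-ene | C=CCCCBr | starting material
24 | methyl methacrylate | C=C(C)C(=O)OC | starting material
25 | methyl (2E)-6-bromo-2-methylhex-2-enoate | COC(=O)/C(C)=C/CCCBr | intermediate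
26 | methyl (2E)-2-methyl-6-[(1-phenyl-1H-tetrazol-5-yl)sulfanyl]hex-2-enoate | COC(=O)/C(C)=C/CCCSc1nnnn1-c1ccccc1 | intermediate
27 | methyl (2E)-2-methyl-6-[(1-phenyl-1H-tetrazol-5-yl)sulfonyl]hex-2-enoate | COC(=O)/C(C)=C/CCCS(=O)(=O)c1nnnn1-c1ccccc1 | intermediate
28 | methyl (2E,6E)-2-methyl-7-[(2R,3R)-3-(2-methylpropyl)oxiran-2-yl]hepta-2,6-dienoate | COC(=O)/C(C)=C/CC/C=C/[C@H]1O[C@@H]1CC(C)C | intermediate
29 | (2E,6E)-2-methyl-7-[(2R,3R)-3-(2-methylpropyl)oxiran-2-yl]hepta-2,6-dienoic acid | OC(=O)/C(C)=C/CC/C=C/[C@H]1O[C@@H]1CC(C)C | intermediate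
30 | 2-(tert-butyldimethylsilyl)-1,3-dithiane | CC(C)(C)[Si](C)(C)C1SCCCS1 | starting material
31 | 2-lithio-2-(tert-butyldimethylsilyl)-1,3-dithiane (not isolated) | [Li]C1(SCCCS1)[Si](C)(C)C(C)(C)C | intermediate
32 | lithium (2R,4S,5E)-1-[2-(tert-butyldimethylsilyl)-1,3-dithian-2-yl]-4,6-dimethyl-4-(triethylsilyloxy)octa-5,7-dien-2-olate (not isolated) | C=C/C(C)=C/[C@@](C)(O[Si](CC)(CC)CC)C[C@@H](O[Li])CC1(SCCCS1)[Si](C)(C)C(C)(C)C | intermediate
33 | 2-lithio-2-[(2R,4S,5E)-2-(tert-butyldimethylsilyloxy)-4,6-dimethyl-4-(triethylsilyloxy)octa-5,7-dien-1-yl]-1,3-dithiane (not isolated) | C=C/C(C)=C/[C@@](C)(O[Si](CC)(CC)CC)C[C@@H](O[Si](C)(C)C(C)(C)C)CC1([Li])SCCCS1 | intermediate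
34 | (2S,3S,5R)-2-(tert-butyldimethylsilyloxy)-1-{2-[(2R,4S,5E)-2-(tert-butyldimethylsilyloxy)-4,6-dimethyl-4-(triethylsilyloxy)octa-5,7-dien-1-yl]-1,3-dithian-2-yl}-5-hydroxy-3-methylhexan-1-one | C=C/C(C)=C/[C@@](C)(O[Si](CC)(CC)CC)C[C@@H](O[Si](C)(C)C(C)(C)C)CC1(SCCCS1)C(=O)[C@@H](O[Si](C)(C)C(C)(C)C)[C@@H](C)C[C@@H](C)O | intermediate
35 | (1R,2S,3S,5R)-2-(tert-butyldimethylsilyloxy)-1-{2-[(2R,4S,5E)-2-(tert-butyldimethylsilyloxy)-4,6-dimethyl-4-(triethylsilyloxy)octa-5,7-dien-1-yl]-1,3-dithian-2-yl}-3-methylhexane-1,5-diol | C=C/C(C)=C/[C@@](C)(O[Si](CC)(CC)CC)C[C@@H](O[Si](C)(C)C(C)(C)C)CC1(SCCCS1)[C@H](O)[C@@H](O[Si](C)(C)C(C)(C)C)[C@@H](C)C[C@@H](C)O | intermediate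
36 | (2E,6E)-2-methyl-7-[(2R,3R)-3-(2-methylpropyl)oxiran-2-yl]hepta-2,6-dienoic 2,4,6-trichlorobenzoic anhydride (not isolated) | O=C(OC(=O)c1c(Cl)cc(Cl)cc1Cl)/C(C)=C/CC/C=C/[C@H]1O[C@@H]1CC(C)C | intermediate
37 | (2R,4S,5S,6R)-5-(tert-butyldimethylsilyloxy)-6-{2-[(2R,4S,5E)-2-(tert-butyldimethylsilyloxy)-4,6-dimethyl-4-(triethylsilyloxy)octa-5,7-dien-1-yl]-1,3-dithian-2-yl}-6-hydroxy-4-methylhexan-2-yl (2E,6E)-2-methyl-7-[(2R,3R)-3-(2-methylpropyl)oxiran-2-yl]hepta-2,6-dienoate | C=C/C(C)=C/[C@@](C)(O[Si](CC)(CC)CC)C[C@@H](O[Si](C)(C)C(C)(C)C)CC1(SCCCS1)[C@H](O)[C@@H](O[Si](C)(C)C(C)(C)C)[C@@H](C)C[C@@H](C)OC(=O)/C(C)=C/CC/C=C/[C@H]1O[C@@H]1CC(C)C | intermediate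
38 | (2R,4S,5S,6R,9R,11S,12E)-5,9-bis(tert-butyldimethylsilyloxy)-6-hydroxy-4,11,13-trimethyl-7-oxo-11-(triethylsilyloxy)pentadeca-12,14-dien-2-yl (2E,6E)-2-methyl-7-[(2R,3R)-3-(2-methylpropyl)oxiran-2-yl]hepta-2,6-dienoate | C=C/C(C)=C/[C@@](C)(O[Si](CC)(CC)CC)C[C@@H](O[Si](C)(C)C(C)(C)C)CC(=O)[C@H](O)[C@@H](O[Si](C)(C)C(C)(C)C)[C@@H](C)C[C@@H](C)OC(=O)/C(C)=C/CC/C=C/[C@H]1O[C@@H]1CC(C)C | intermediate
39 | (2R,4S,5S,6R,9R,11S,12E)-5,6,9,11-tetrahydroxy-4,11,13-trimethyl-7-oxopentadeca-12,14-dien-2-yl (2E,6E)-2-methyl-7-[(2R,3R)-3-(2-methylpropyl)oxiran-2-yl]hepta-2,6-dienoate (CNP0145465.1) | C=C/C(C)=C/[C@@](C)(O)C[C@@H](O)CC(=O)[C@H](O)[C@@H](O)[C@@H](C)C[C@@H](C)OC(=O)/C(C)=C/CC/C=C/[C@H]1O[C@@H]1CC(C)C | target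

**Count**
Total steps: 27. Longest linear sequence: 12 steps (steps 1–7, then 23–27).

**Three steps most likely to fail**

Step 23. The hindered, strongly basic carbanion 33 may take the C11 proton of lactone 17 (enolisation) instead of adding to its carbonyl, or the silyl group may migrate within the lactolate before the quench; either would return protonated dithiane and lower the yield. Fallback, setting out from 17: the lactone is opened with MeNH(OMe)·HCl and AlMe3 (CH2Cl2, 0 °C → rt) to the hydroxy amide (2S,3S,5R)-2-(tert-butyldimethylsilyloxy)-5-hydroxy-N-methoxy-N,3-dimethylhexanamide F1. Its free hydroxyl is capped at once (TMSCl, imidazole, CH2Cl2) to give (2S,3S,5R)-2-(tert-butyldimethylsilyloxy)-N-methoxy-N,3-dimethyl-5-(trimethylsilyloxy)hexanamide F2. F2 is then used in place of 17 in the same one-flask sequence with 30 and 8. An N-methoxy-N-methylamide forms a chelated tetrahedral adduct that enolises less readily and cannot add twice. A citric acid work-up removes the trimethylsilyl group, and the route is rejoined at 34.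

Step 24. Poor facial selectivity would result if chelation or the steric demand of the neighbouring dithiane overrides the Felkin–Anh preference, giving the C10 epimer. Fallback, setting out from 34: substrate control is replaced by reagent control, reduction with (S)-2-methyl-CBS-oxazaborolidine and catecholborane in toluene at −78 °C. 2-Acyl-1,3-dithianes are good substrates for this reduction because the dithianyl carbon acts as the large group; the catalyst antipode should be checked on the first run. Catecholborane is chosen because it should not hydroborate the diene at this temperature. The product is 35 itself, so the route is rejoined at 35 and no new compound is made (F0).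

Step 26. S-Methylation of the neopentyl-like dithiane may be slow, and long warming with iodide present could open the vinyl oxirane or cost the tertiary allylic silyl ether. Fallback, setting out from 35: the order of the last steps is changed so that the ketone is unmasked before the oxirane-bearing acid is attached. Hg(ClO4)2 and CaCO3 in THF/H2O at 0 °C should cleave the dithiane within minutes and give the keto diol (2R,4S,5S,6R,9R,11S,12E)-5,9-bis(tert-butyldimethylsilyloxy)-2,6-dihydroxy-4,11,13-trimethyl-11-(triethylsilyloxy)pentadeca-12,14-dien-7-one F3. F3 is then esterified at the C14 hydroxyl with 29 under the Yamaguchi conditions of step 25, with short reaction time and little DMAP to protect C10 from epimerisation; the C10 hydroxyl is hindered and hydrogen-bonded to the ketone. The route is rejoined at 38.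

Further compounds
F1 | step 23 | (2S,3S,5R)-2-(tert-butyldimethylsilyloxy)-5-hydroxy-N-methoxy-N,3-dimethylhexanamide | CON(C)C(=O)[C@@H](O[Si](C)(C)C(C)(C)C)[C@@H](C)C[C@@H](C)O
F2 | step 23 | (2S,3S,5R)-2-(tert-butyldimethylsilyloxy)-N-methoxy-N,3-dimethyl-5-(trimethylsilyloxy)hexanamide | CON(C)C(=O)[C@@H](O[Si](C)(C)C(C)(C)C)[C@@H](C)C[C@@H](C)O[Si](C)(C)C
F0 | step 24 | none | none
F3 | step 26 | (2R,4S,5S,6R,9R,11S,12E)-5,9-bis(tert-butyldimethylsilyloxy)-2,6-dihydroxy-4,11,13-trimethyl-11-(triethylsilyloxy)pentadeca-12,14-dien-7-one | C=C/C(C)=C/[C@@](C)(O[Si](CC)(CC)CC)C[C@@H](O[Si](C)(C)C(C)(C)C)CC(=O)[C@H](O)[C@@H](O[Si](C)(C)C(C)(C)C)[C@@H](C)C[C@@H](C)O
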